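**Plan**

1. Daucane numbering is used: the five-membered ring B is C1–C5 (methyl on C1, oxygen on C2 and C4, isopropyl on C4), the seven-membered ring A is C1, C5 and C6–C10 (oxygen on C6, methyl on C8, C8=C9). β is the face of the C1 methyl group.
2. The retrosynthesis cuts the two angelate C–O bonds first, then the C7–C8 bond of ring A. On ring B it then cuts the C1–C10 bond (enolate alkylation), the C5–C6 bond (conjugate addition) and the C4–isopropyl bond (carbonyl addition), which leads back to 2-methylcyclopent-2-en-1-one.
3. The ring A cut is possible because C7 is the single methylene between the oxygen-bearing C6 and the C8=C9 double bond. With C6 as a methyl ketone on C5, C7 is an enolate carbon and C8 is the halide-bearing carbon of a (Z)-alkenyl chloride chain on C1.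
4. In the forward direction ring B is fully substituted first (steps 1–13), ring A is closed by palladium-catalysed ketone α-alkenylation (step 14), and C6 reduction followed by two successive angeloylations (C6, then C2) finishes the route.
5. A CBS reduction sets a temporary carbinol at C2 that steers the isopropyl group onto C4. C4 then controls the rest: vinyl enters C5 anti to isopropyl, the side chain enters C1 anti to vinyl, and the β C4 hydroxyl delivers hydride to the β faces of the C2 and C6 ketones, giving both α alcohols.

Key step: step 14

Remark: (Z)-1,3-dichlorobut-2-ene is taken to be available as the pure Z isomer; if only the commercial isomer mixture is at hand, it is fractionally distilled first.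

**Route**

Step 1
Reactants: 1 2-methylcyclopent-2-en-1-one
Product: 2 (R)-2-methylcyclopent-2-en-1-ol
Conditions: (S)-1-methyl-3,3-diphenyltetrahydro-1H,3H-pyrrolo[1,2-c][1,3,2]oxazaborole (10 mol %), BH3·SMe2, THF, −20 °C; MeOH quench
Reagents that add atoms: none
Why: CBS (Corey–Bakshi–Shibata) reduction, in which the ketone binds to the boron of the (S)-oxazaborolidine with its methyl-bearing alkenyl side as the large group, so that hydride from the coordinated borane should reach one face and give the R allylic alcohol, the centre that later fixes the absolute configuration of C4.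

Step 2
Reactants: 2 (R)-2-methylcyclopent-2-en-1-ol
Product: 3 (R)-tert-butyldimethyl[(2-methylcyclopent-2-en-1-yl)oxy]silane
Conditions: t-BuMe2SiCl, imidazole, DMF, rt
Reagents that add atoms: tert-butyldimethylsilyl chloride, CC(C)(C)[Si](C)(C)Cl
Why: Imidazole-promoted silyl ether formation on a secondary allylic alcohol, needed so that the oxidation of step 3 attacks the ring methylene and not the carbinol.

Step 3
Reactants: 3 (R)-tert-butyldimethyl[(2-methylcyclopent-2-en-1-yl)oxy]silane
Product: 4 (R)-4-[(tert-butyldimethylsilyl)oxy]-3-methylcyclopent-2-en-1-one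
Conditions: CrO3, 3,5-dimethylpyrazole, CH2Cl2, −20 °C
Reagents that add atoms: chromium trioxide, O=[Cr](=O)=O
Why: Allylic oxidation with the CrO3–3,5-dimethylpyrazole complex should convert the ring methylene next to the vinylic CH into the enone carbonyl, the silyloxy-bearing carbon being shielded and the methyl group less reactive, and the stereocentre is not touched.

Step 4
Reactants: 4 (R)-4-[(tert-butyldimethylsilyl)oxy]-3-methylcyclopent-2-en-1-one
Product: 5 (1R,4R)-4-[(tert-butyldimethylsilyl)oxy]-3-methyl-1-(propan-2-yl)cyclopent-2-en-1-ol (isopropyl trans to the silyloxy group)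
Conditions: i-PrMgCl, CeCl3, THF, −78 °C
Reagents that add atoms: isopropylmagnesium chloride, CC(C)[Mg]Cl
Why: 1,2-Addition of an organocerium reagent suppresses enolisation, β-hydride reduction and conjugate addition, and the nucleophile should approach the carbonyl anti to the bulky silyloxy group across the ring, which sets the tertiary carbinol (the future C4) as R with hydroxyl cis to the silyloxy group.

Step 5
Reactants: 5 (1R,4R)-4-[(tert-butyldimethylsilyl)oxy]-3-methyl-1-(propan-2-yl)cyclopent-2-en-1-ol
Product: 6 (1R,4R)-3-methyl-1-(propan-2-yl)cyclopent-2-ene-1,4-diol (cis-diol)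
Conditions: n-Bu4NF, THF, 0 °C to rt
Reagents that add atoms: none
Why: Fluoride-mediated desilylation under non-acidic conditions, chosen because the tertiary allylic alcohol would ionise in acid, and any minor diastereomer from step 4 can be removed by chromatography at this stage so that the enantiomeric purity of the next compound is not eroded.

Step 6
Reactants: 6 (1R,4R)-3-methyl-1-(propan-2-yl)cyclopent-2-ene-1,4-diol
Product: 7 (R)-4-hydroxy-2-methyl-4-(propan-2-yl)cyclopent-2-en-1-one
Conditions: MnO2, CH2Cl2, rt
Reagents that add atoms: none
Why: Allylic alcohol oxidation with MnO2 touches only the secondary allylic hydroxyl, which removes the temporary stereocentre and leaves the tertiary carbinol as the single stereocentre of the enone.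

Step 7
Reactants: 7 (R)-4-hydroxy-2-methyl-4-(propan-2-yl)cyclopent-2-en-1-one
Product: 8 (R)-2-methyl-4-(propan-2-yl)-4-[(trimethylsilyl)oxy]cyclopent-2-en-1-one
Conditions: Me3SiCl, imidazole, DMF, 0 °C to rt
Reagents that add atoms: chlorotrimethylsilane, C[Si](C)(C)Cl
Why: Imidazole-promoted silylation caps the tertiary hydroxyl as a small trimethylsilyl ether that tolerates the organometallic steps, keeps the oxygen face of C4 open and is shed by dilute acid in step 10.

Step 8
Reactants: 8 (R)-2-methyl-4-(propan-2-yl)-4-[(trimethylsilyl)oxy]cyclopent-2-en-1-one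
Product: 9 {[(3R,4R)-3-ethenyl-2-methyl-4-(propan-2-yl)-4-(trimethylsilyloxy)cyclopent-1-en-1-yl]oxy}trimethylsilane (vinyl cis to the C4 silyloxy group)
Conditions: CH2=CHMgBr, CuBr·SMe2 (10 mol %), Me3SiCl, hexamethylphosphoramide, THF, −78 °C; Et3N, pentane work-up
Reagents that add atoms: vinylmagnesium bromide, C=C[Mg]Br; chlorotrimethylsilane, C[Si](C)(C)Cl
Why: Copper-catalysed conjugate addition of the Grignard reagent with Me3SiCl trapping, in which the vinyl group should enter C5 on the face opposite the isopropyl group of the neighbouring quaternary C4, that is cis to the small silyloxy group, while the silyl enol ether locks in the enolate regiochemistry needed for step 10.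

Step 9
Reactants: 10 (Z)-1,3-dichlorobut-2-ene
Product: 11 (Z)-3-chloro-1-iodobut-2-ene
Conditions: NaI, acetone, rt, dark
Reagents that add atoms: sodium iodide, [Na+].[I-]
Why: Finkelstein halide exchange by SN2 displacement at the allylic carbon, driven by precipitation of NaCl, leaves the alkenyl chloride and its Z geometry untouched and gives a more reactive alkylating agent.

Step 10
Reactants: 9 {[(3R,4R)-3-ethenyl-2-methyl-4-(propan-2-yl)-4-(trimethylsilyloxy)cyclopent-1-en-1-yl]oxy}trimethylsilane, 11 (Z)-3-chloro-1-iodobut-2-ene
Product: 14 (2R,3R,4R)-2-[(2Z)-3-chlorobut-2-en-1-yl]-3-ethenyl-4-hydroxy-2-methyl-4-(propan-2-yl)cyclopentan-1-one, via lithium enolate 12 (not isolated), via silyl ether ketone 13 (not isolated)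
Conditions: MeLi, THF, 0 °C; then 11, N,N'-dimethylpropyleneurea, −78 to −20 °C; then 1 M HCl, THF, 0 °C
Reagents that add atoms: none
Why: MeLi cleaves the enol silyl ether to the regiodefined lithium enolate 12, whose C-alkylation (enolate alkylation) by the allylic iodide should occur anti to the neighbouring vinyl group and so set the quaternary C1 with methyl β and the side chain α, and dilute acid on work-up removes the tertiary trimethylsilyl ether of 13.

Step 11
Reactants: 14 (2R,3R,4R)-2-[(2Z)-3-chlorobut-2-en-1-yl]-3-ethenyl-4-hydroxy-2-methyl-4-(propan-2-yl)cyclopentan-1-one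
Product: 15 (1R,3S,4R,5R)-4-[(2Z)-3-chlorobut-2-en-1-yl]-5-ethenyl-4-methyl-1-(propan-2-yl)cyclopentane-1,3-diol (trans-1,3-diol; C2 hydroxyl α)
Conditions: Me4NBH(OAc)3, MeCN–AcOH, −20 °C to rt
Reagents that add atoms: none
Why: Evans–Saksena hydroxyl-directed reduction, in which the β C4 hydroxyl exchanges onto boron and delivers hydride intramolecularly to the β face of the C2 ketone, should give the α alcohol that steric control would not favour, while the alkenes and the alkenyl chloride are inert to triacetoxyborohydride.

Step 12
Reactants: 15 (1R,3S,4R,5R)-4-[(2Z)-3-chlorobut-2-en-1-yl]-5-ethenyl-4-methyl-1-(propan-2-yl)cyclopentane-1,3-diol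
Product: 16 bis(triethylsilyl) ether of diol 15 (C2 α-OSiEt3, C4 β-OSiEt3)
Conditions: Et3SiOTf, 2,6-lutidine, CH2Cl2, −78 to 0 °C
Reagents that add atoms: triethylsilyl trifluoromethanesulfonate, CC[Si](CC)(CC)OS(=O)(=O)C(F)(F)F
Why: Silyl ether formation with a silyl triflate and 2,6-lutidine covers the secondary and the hindered tertiary hydroxyl alike, which protects them from the base of step 14 and blocks retro-aldol cleavage once C6 is a ketone.

Step 13
Reactants: 16 bis(triethylsilyl) ether of diol 15
Product: 17 ring B methyl ketone with C1 β-methyl and α-[(Z)-3-chlorobut-2-enyl], C2 α-OSiEt3, C4 β-OSiEt3 and α-isopropyl, C5 β-acetyl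
Conditions: PdCl2 (10 mol %), Cu(OAc)2 (20 mol %), O2 (1 atm), N,N-dimethylacetamide–H2O (7:1), rt
Reagents that add atoms: water, O
Why: Wacker–Tsuji oxidation converts the terminal vinyl group with Markovnikov selectivity into the methyl ketone, the trisubstituted alkenyl chloride being too hindered and electron-poor to react and the acetate-buffered copper co-oxidant sparing the silyl ethers.

Step 14
Reactants: 17 ring B methyl ketone with C5 β-acetyl and C1 α-[(Z)-3-chlorobut-2-enyl]
Product: 19 2α,4β-bis(triethylsilyloxy)dauc-8-en-6-one (trans ring fusion; 1β-methyl; 5α-H), via sodium dienolate 18 (not isolated)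
Conditions: Pd(OAc)2 (10 mol %), P(t-Bu)3·HBF4 (20 mol %), NaOt-Bu (2.5 equiv), toluene (high dilution), 70 °C; then cold aqueous NH4Cl
Reagents that add atoms: none
Why: Zerovalent palladium, formed in the flask from Pd(OAc)2 and P(t-Bu)3, inserts into the C8–Cl bond of the (Z)-alkenyl chloride with retention of geometry, the sodium enolate of the methyl ketone replaces chloride on palladium and binds through C7, and reductive elimination from the eight-membered palladacycle forms the C7–C8 bond. The closest known reaction type is the palladium-catalysed α-alkenylation of ketone enolates with alkenyl halides, run here intramolecularly, with the bulky electron-rich phosphine that an alkenyl chloride requires. Ring A closes as a seven-membered ring by this reductive elimination, with the enolate double bond inside the new ring (enolendo) and chloride leaving from the ring carbon C8, and only the Z chloride, which holds C8 cis to C10, can reach C7. No stereocentre is created; C1, C2, C4 and C5 are carried through, and the trans arrangement of the two reacting arms on C1 and C5 becomes the trans ring fusion. The step needs site selectivity for the C7 methyl enolate over the C5 methine enolate, which would give a five-membered ring and open the way to loss of the C4 silyloxy group, and this rests on the hindrance of C5 between two fully substituted carbons. The product stays in the flask as the extended dienolate 18 because more than two equivalents of base are used, and kinetic protonation at C7 on cold work-up should keep the double bond at C8–C9 out of conjugation.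

Step 15
Reactants: 19 2α,4β-bis(triethylsilyloxy)dauc-8-en-6-one
Product: 20 2α,4β-dihydroxydauc-8-en-6-one
Conditions: HF·pyridine, pyridine, THF, 0 °C to rt
Reagents that add atoms: none
Why: Fluoride-mediated desilylation with buffered HF·pyridine removes both triethylsilyl groups without the base that would trigger retro-aldol cleavage of the β-hydroxy ketone or conjugation of the β,γ-enone.

Step 16
Reactants: 20 2α,4β-dihydroxydauc-8-en-6-one
Product: 21 dauc-8-ene-2α,4β,6α-triol
Conditions: Me4NBH(OAc)3, MeCN–AcOH, −30 to 0 °C
Reagents that add atoms: none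
Why: Evans–Saksena hydroxyl-directed reduction, in which the β C4 hydroxyl lies beside the β face of the C6 carbonyl (the face that the angular methyl closes to external hydride) and delivers hydride there, should give the 6α alcohol, the C2 hydroxyl being too remote to compete and the undirected reagent too weak to reduce the ketone.

Step 17
Reactants: 21 dauc-8-ene-2α,4β,6α-triol, 22 angelic acid
Product: 23 6α-(angeloyloxy)dauc-8-ene-2α,4β-diol
Conditions: 22 (1.1 equiv), 2,4,6-trichlorobenzoyl chloride (1.1 equiv), Et3N, toluene, rt; then 21, 40 °C
Reagents that add atoms: none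
Why: Yamaguchi esterification through the mixed anhydride, run with close to one equivalent of acyl donor and without the nucleophilic catalyst that isomerises angelates to tiglates, should acylate the C6 hydroxyl (its carbinol carbon lies between a methine and a methylene of the flexible ring A) ahead of the neopentyl C2 hydroxyl next to the quaternary C1, the tertiary C4 hydroxyl being inert, and any C2 ester or diester formed alongside need not be separated because step 18 converges it on the same product.

Step 18
Reactants: 23 6α-(angeloyloxy)dauc-8-ene-2α,4β-diol, 22 angelic acid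
Product: 24 2α,6α-bis(angeloyloxy)dauc-8-en-4β-ol (CNP0303897.1)
Conditions: 22 (4 equiv), 2,4,6-trichlorobenzoyl chloride (4 equiv), Et3N, toluene, rt; then 23, 80 °C
Reagents that add atoms: none
Why: Yamaguchi esterification with an excess of the mixed anhydride at higher temperature should acylate the remaining neopentyl C2 hydroxyl, again without a nucleophilic catalyst so that both esters keep the Z geometry, while the hindered tertiary C4 hydroxyl stays free.

**Compound list**

1 | 2-methylcyclopent-2-en-1-one | CC1=CCCC1=O | starting material
2 | (R)-2-methylcyclopent-2-en-1-ol | O[C@@H]1CCC=C1C | intermediate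
3 | (R)-tert-butyldimethyl[(2-methylcyclopent-2-en-1-yl)oxy]silane | CC(C)(C)[Si](C)(C)O[C@@H]1CCC=C1C | intermediate
4 | (R)-4-[(tert-butyldimethylsilyl)oxy]-3-methylcyclopent-2-en-1-one | CC(C)(C)[Si](C)(C)O[C@@H]1CC(=O)C=C1C | intermediate
5 | (1R,4R)-4-[(tert-butyldimethylsilyl)oxy]-3-methyl-1-(propan-2-yl)cyclopent-2-en-1-ol | CC(C)(C)[Si](C)(C)O[C@@H]1C[C@@](O)(C(C)C)C=C1C | intermediate
6 | (1R,4R)-3-methyl-1-(propan-2-yl)cyclopent-2-ene-1,4-diol | O[C@@H]1C[C@@](O)(C(C)C)C=C1C | intermediate
7 | (R)-4-hydroxy-2-methyl-4-(propan-2-yl)cyclopent-2-en-1-one | O=C1C[C@@](O)(C(C)C)C=C1C | intermediate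
8 | (R)-2-methyl-4-(propan-2-yl)-4-[(trimethylsilyl)oxy]cyclopent-2-en-1-one | O=C1C[C@@](O[Si](C)(C)C)(C(C)C)C=C1C | intermediate
9 | {[(3R,4R)-3-ethenyl-2-methyl-4-(propan-2-yl)-4-(trimethylsilyloxy)cyclopent-1-en-1-yl]oxy}trimethylsilane | C[Si](C)(C)OC1=C(C)[C@@H](C=C)[C@](O[Si](C)(C)C)(C(C)C)C1 | intermediate
10 | (Z)-1,3-dichlorobut-2-ene | ClC/C=C(/C)Cl | starting material
11 | (Z)-3-chloro-1-iodobut-2-ene | IC/C=C(/C)Cl | intermediate
12 | lithium enolate of 9 (enol OSiMe3 replaced by OLi) | [Li]OC1=C(C)[C@@H](C=C)[C@](O[Si](C)(C)C)(C(C)C)C1 | intermediate (not isolated)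
13 | (2R,3R,4R)-2-[(2Z)-3-chlorobut-2-en-1-yl]-3-ethenyl-2-methyl-4-(propan-2-yl)-4-[(trimethylsilyl)oxy]cyclopentan-1-one | O=C1C[C@@](O[Si](C)(C)C)(C(C)C)[C@H](C=C)[C@@]1(C)C/C=C(/C)Cl | intermediate (not isolated)
14 | (2R,3R,4R)-2-[(2Z)-3-chlorobut-2-en-1-yl]-3-ethenyl-4-hydroxy-2-methyl-4-(propan-2-yl)cyclopentan-1-one | O=C1C[C@@](O)(C(C)C)[C@H](C=C)[C@@]1(C)C/C=C(/C)Cl | intermediate
15 | (1R,3S,4R,5R)-4-[(2Z)-3-chlorobut-2-en-1-yl]-5-ethenyl-4-methyl-1-(propan-2-yl)cyclopentane-1,3-diol | O[C@H]1C[C@@](O)(C(C)C)[C@H](C=C)[C@@]1(C)C/C=C(/C)Cl | intermediate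
16 | bis(triethylsilyl) ether of diol 15 | CC[Si](CC)(CC)O[C@H]1C[C@@](O[Si](CC)(CC)CC)(C(C)C)[C@H](C=C)[C@@]1(C)C/C=C(/C)Cl | intermediate
17 | ring B methyl ketone: C1 β-methyl and α-[(Z)-3-chlorobut-2-enyl], C2 α-OSiEt3, C4 β-OSiEt3 and α-isopropyl, C5 β-acetyl | CC[Si](CC)(CC)O[C@H]1C[C@@](O[Si](CC)(CC)CC)(C(C)C)[C@H](C(C)=O)[C@@]1(C)C/C=C(/C)Cl | intermediate
18 | sodium dienolate of 19 (C6 ONa, C6=C7 and C8=C9) | [Na]OC1=CC(C)=CC[C@@]2(C)[C@@H](O[Si](CC)(CC)CC)C[C@@](O[Si](CC)(CC)CC)(C(C)C)[C@H]12 | intermediate (not isolated)
19 | 2α,4β-bis(triethylsilyloxy)dauc-8-en-6-one | O=C1CC(C)=CC[C@@]2(C)[C@@H](O[Si](CC)(CC)CC)C[C@@](O[Si](CC)(CC)CC)(C(C)C)[C@H]12 | intermediate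
20 | 2α,4β-dihydroxydauc-8-en-6-one | O=C1CC(C)=CC[C@@]2(C)[C@@H](O)C[C@@](O)(C(C)C)[C@H]12 | intermediate
21 | dauc-8-ene-2α,4β,6α-triol | O[C@H]1CC(C)=CC[C@@]2(C)[C@@H](O)C[C@@](O)(C(C)C)[C@H]12 | intermediate
22 | angelic acid, (Z)-2-methylbut-2-enoic acid | C/C=C(/C)C(=O)O | starting material
23 | 6α-(angeloyloxy)dauc-8-ene-2α,4β-diol | C/C=C(/C)C(=O)O[C@H]1CC(C)=CC[C@@]2(C)[C@@H](O)C[C@@](O)(C(C)C)[C@H]12 | intermediate
24 | 2α,6α-bis(angeloyloxy)dauc-8-en-4β-ol (CNP0303897.1) | C/C=C(/C)C(=O)O[C@H]1CC(C)=CC[C@@]2(C)[C@@H](OC(=O)/C(C)=C\C)C[C@@](O)(C(C)C)[C@H]12 | target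

**Step count**

Total: 18 steps. Longest linear sequence: 17 steps (steps 1–8 and 10–18 from 1); step 9 is a one-step side branch.

**Steps most likely to fail**

Step 8. The vinyl group may enter with poor facial selectivity, because attack anti to the C4 oxygen competes with attack anti to the isopropyl group. That would put C5, and then C1, in the wrong relation to C4. The fallback sets out from hydroxy enone 7 and uses the free hydroxyl as the controlling element. Excess vinylmagnesium bromide in THF (−78 to 0 °C, no copper) first forms the bromomagnesium alkoxide, which holds a second equivalent of the reagent and delivers the vinyl group to C5 on the oxygen face. This is an alkoxide-directed conjugate addition, reinforced by the isopropyl group on the other face. The resulting bis(bromomagnesium) alkoxide enolate F1 is silylated in the flask with Me3SiCl, Et3N and hexamethylphosphoramide, and the fallback comes back to the route at 9.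

Step 14. Three processes may interfere under the strongly basic conditions: slow insertion of palladium into the alkenyl chloride, elimination of the C4 silyloxy group through the C5 enolate, and migration of the C8–C9 double bond into conjugation. The fallback sets out from 17 and separates enolate formation from the coupling. Kinetic deprotonation at the methyl group (LiN(i-Pr)2, Me3SiCl, THF, −78 °C) gives the trimethylsilyl enol ether F2. It is cyclised without free base through the tin enolate made in the flask (Pd(OAc)2, P(t-Bu)3, n-Bu3SnF, CsF, toluene, 85 °C), a known palladium-catalysed coupling of enol silyl ethers with halides. The fallback comes back to the route at 19.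

Step 17. The first acylation may show poor site selectivity between the two hindered secondary hydroxyls, and the forcing conditions that the second acylation then needs may isomerise the angeloyl group to the E (tigloyl) form. The fallback sets out from triol 21, needs no distinction between the two hydroxyls and builds the Z double bonds after the ester bonds. Both secondary hydroxyls are esterified with 2-[bis(2,2,2-trifluoroethoxy)phosphoryl]propanoic acid (N,N'-dicyclohexylcarbodiimide, 4-(dimethylamino)pyridine, CH2Cl2) to give the bis(phosphonopropanoate) F3. A double Still–Gennari olefination with acetaldehyde (KN(SiMe3)2, 18-crown-6, THF, −78 °C) then forms both (Z)-2-methylbut-2-enoates, and the fallback comes back to the route at 24, so that it replaces steps 17 and 18 together.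

**Further compounds**

F1 | step 8 | bis(bromomagnesium) alkoxide enolate from directed vinyl addition to 7 | Br[Mg]OC1=C(C)[C@@H](C=C)[C@](O[Mg]Br)(C(C)C)C1
F2 | step 14 | trimethylsilyl enol ether of methyl ketone 17 (C6 OSiMe3, C6=C7) | CC[Si](CC)(CC)O[C@H]1C[C@@](O[Si](CC)(CC)CC)(C(C)C)[C@H](C(=C)O[Si](C)(C)C)[C@@]1(C)C/C=C(/C)Cl
F3 | step 17 | 2,6-bis{2-[bis(2,2,2-trifluoroethoxy)phosphoryl]propanoate} of triol 21 | CC(C(=O)O[C@H]1CC(C)=CC[C@@]2(C)[C@@H](OC(=O)C(C)P(=O)(OCC(F)(F)F)OCC(F)(F)F)C[C@@](O)(C(C)C)[C@H]12)P(=O)(OCC(F)(F)F)OCC(F)(F)F
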